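**Retrosynthetic overview**

1. Feature: in ring C (C3a–C4–C5–C6–C7–C7a) the C4 bromide is cis to the angular C3a methyl, next to the trans C3a–C7a fusion with ring B. An (E)-bromoalkene adding across a diene gives exactly this pattern, so C3a–C7a and C4–C5 are cut together to an acyclic bromo-triene whose C1–C2–C3 tether becomes ring B.
2. Ring A (C1'–C6') is formed last: C2'–C3' and C4'–Br come from bromonium closure of a 1,5-diene with the C1' cation taken by the C8 ester. The C8–C1' bond comes from a C8 aldehyde and a 2-lithio-1,5-diene made from 6-methylhept-5-en-2-one.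
3. The C7 carbinol is hydration of the C6=C7 alkene left by the cycloaddition. The C8 carbinol is set by chelate-controlled reduction from the C2 hydroxyl.
4. The triene comes from a syn-aldol of a dienoyl oxazolidinone (from tiglic aldehyde) with (E)-4-bromo-3-methylbut-3-enal (from but-3-yn-1-ol).
5. Ring order: rings B and C together in step 9, ring A in step 19.

Key step: step 9

Conventions: hydrindane atoms are C1–C7a (ring B = C1, C2, C3, C3a, C7a; ring C = C3a, C4, C5, C6, C7, C7a). C8 is the linking carbinol carbon. Ring A is C1'–C6' (C1' carbinol, C3' gem-dimethyl, C4' bromide). β is the face of the C3a methyl, α the opposite face.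

Remark 1: the tertiary C7 hydroxyl is carried unprotected from step 10 on; being axial and flanked by the ring fusion it is assumed inert to the oxidation, acylation and silyl-cleavage conditions, costing only one extra equivalent of organolithium in step 14.

Remark 2: no element of the substrate is expected to bias the face of bromonium formation at the remote isopropylidene group in step 19, so the C4' epimers are assumed to be separable by chromatography.

**Route**

Step 1
Reactants: 1 but-3-yn-1-ol
Product: 3 (E)-4-bromo-3-methylbut-3-en-1-ol, via alkenylalane 2 (not isolated)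
Conditions: AlMe3 (3 equiv), Cp2ZrCl2 (0.25 equiv), CH2Cl2, 0 °C to rt; then NBS, THF, −30 to 0 °C; aqueous work-up
Reagents that add atoms: trimethylaluminium, C[Al](C)C; N-bromosuccinimide, O=C1CCC(=O)N1Br
Why: Zirconium-catalysed carboalumination adds methyl and aluminium syn across the alkyne with aluminium at the terminus, and bromodealumination keeps the geometry, so bromine ends cis to the methyl group, that is (E).

Step 2
Reactants: 3 (E)-4-bromo-3-methylbut-3-en-1-ol
Product: 4 (E)-4-bromo-3-methylbut-3-enal
Conditions: Dess–Martin periodinane, NaHCO3, CH2Cl2, 0 °C to rt; used crude at once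
Reagents that add atoms: none
Why: Dess–Martin oxidation under buffered, non-basic conditions should give the β,γ-unsaturated aldehyde without moving the double bond into conjugation.

Step 3
Reactants: 5 tiglic aldehyde; 6 triethyl phosphonoacetate
Product: 7 ethyl (2E,4E)-4-methylhexa-2,4-dienoate
Conditions: NaH, THF, 0 °C to rt
Reagents that add atoms: none
Why: Horner–Wadsworth–Emmons olefination with a stabilised phosphonate gives the (E)-enoate and leaves the tiglic double bond untouched.

Step 4
Reactants: 7 ethyl (2E,4E)-4-methylhexa-2,4-dienoate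
Product: 8 (2E,4E)-4-methylhexa-2,4-dienoic acid
Conditions: LiOH, THF/MeOH/H2O, rt; then 1 M HCl
Reagents that add atoms: lithium hydroxide, [Li+].[OH-]
Why: Ester saponification; the dienoate carries no base-sensitive stereocentre.

Step 5
Reactants: 8 (2E,4E)-4-methylhexa-2,4-dienoic acid; 9 (S)-4-benzyloxazolidin-2-one
Product: 11 (S)-4-benzyl-3-[(2E,4E)-4-methylhexa-2,4-dienoyl]oxazolidin-2-one, via mixed anhydride 10 (not isolated)
Conditions: t-BuCOCl, Et3N, THF, −20 °C; then 9, LiCl, rt
Reagents that add atoms: none
Why: N-Acylation of the oxazolidinone through the pivaloyl mixed anhydride, which is attacked at the less hindered dienoyl carbonyl.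

Step 6
Reactants: 11 dienoyl oxazolidinone; 4 (E)-4-bromo-3-methylbut-3-enal
Product: 13 (2S,3R) syn-aldol imide, via boron trienolate 12 (not isolated)
Conditions: Bu2BOTf, Et3N, CH2Cl2, −78 to 0 °C; then 4, −78 to 0 °C; pH 7 buffer, MeOH, 30% H2O2, 0 °C
Reagents that add atoms: none
Why: Evans syn-aldol reaction in its deconjugative form: soft enolisation at the C6 methyl through the diene gives the (Z)-boron trienolate, which reacts at its α-carbon through a chair Zimmerman–Traxler transition state on the face away from the benzyl group, setting the later C1 and C2 syn as (2S,3R) and leaving the (E)-3-methyl-1,3-diene.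

Step 7
Reactants: 13 syn-aldol imide
Product: 14 (2R,3R,5E)-6-bromo-5-methyl-2-[(1E)-2-methylbuta-1,3-dien-1-yl]hex-5-ene-1,3-diol
Conditions: LiBH4, MeOH (1 equiv), THF, 0 °C
Reagents that add atoms: none
Why: Reductive cleavage of the imide gives the primary alcohol and returns the auxiliary without touching the stereocentres.

Step 8
Reactants: 14 triene diol
Product: 15 bis(tert-butyldimethylsilyl) ether of 14 (bromo-triene)
Conditions: TBSOTf, 2,6-lutidine, CH2Cl2, −78 to 0 °C
Reagents that add atoms: tert-butyldimethylsilyl trifluoromethanesulfonate, CC(C)(C)[Si](C)(C)OS(=O)(=O)C(F)(F)F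
Why: Silylation of both hydroxyls with the silyl triflate and a hindered base, mild enough for the diene and the bromoalkene.

Step 9
Reactants: 15 bromo-triene
Product: 16 4β-bromo trans-hydrindene (1α-silyloxymethyl; 2α-silyloxy; 3aβ-methyl; 7aα-H; C6=C7)
Conditions: PhMe (0.01 M, degassed), BHT (0.1 equiv), sealed tube, 190 °C, 24–48 h
Reagents that add atoms: none
Why: This is the thermal intramolecular Diels–Alder reaction of a 1,6,8-nonatriene, the known route to hydrindenes: the (E)-bromoalkene C3a=C4 adds suprafacially across C7a and C5 of the (E)-diene in one concerted step. Ring B closes as the tether ring through the new C3a–C7a bond, and ring C closes as the six-membered cycloadduct through C3a–C7a and C4–C5. C4 is fixed by the alkene geometry, so bromine stays cis to the C3a methyl and ends equatorial; C7a is fixed by C1, whose hydrogen eclipses the diene to avoid 1,3-allylic strain with the C7 methyl, which leaves the tether on one diene face; C3a follows from the fold of the tether. The step needs the trans-fused fold (tether carbon C3 exo, dienophile methyl endo) over the cis-fused one, and only in the trans fold does the angular methyl stay off the α face that carries both the C2 silyloxy and the C1 silyloxymethyl groups. That preference is expected to be moderate and the unactivated trisubstituted dienophile needs about 190 °C, so the risk of the route sits here.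

Step 10
Reactants: 16 trans-hydrindene
Product: 18 C7 tertiary alcohol (7β-OH; 7α-methyl), via organomercurial 17 (not isolated)
Conditions: Hg(OAc)2, THF/H2O (1:1), rt; then 3 M NaOH, NaBH4, 0 °C
Reagents that add atoms: water, O
Why: Oxymercuration–demercuration (Markovnikov hydration): mercury takes the α face away from the angular methyl and water opens the mercurinium ion at the tertiary C7 in the trans-diaxial sense from the β face, so the C7 hydroxyl is axial and syn to the C3a methyl, after which NaBH4 replaces mercury at C6 by hydrogen.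

Step 11
Reactants: 18 C7 tertiary alcohol
Product: 19 primary alcohol (C2 silyl ether kept)
Conditions: HF·pyridine, pyridine, THF, 0 °C
Reagents that add atoms: none
Why: Selective cleavage of the primary silyl ether with buffered fluoride, the hindered secondary ether reacting far more slowly.

Step 12
Reactants: 19 primary alcohol
Product: 20 C8 aldehyde
Conditions: Dess–Martin periodinane, NaHCO3, CH2Cl2, 0 °C to rt
Reagents that add atoms: none
Why: Dess–Martin oxidation of the primary alcohol; the buffered conditions should keep the α-stereocentre C1 and the β-silyloxy group intact.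

Step 13
Reactants: 21 6-methylhept-5-en-2-one; 22 2,4,6-triisopropylbenzenesulfonohydrazide
Product: 23 6-methylhept-5-en-2-one 2,4,6-triisopropylbenzenesulfonylhydrazone
Conditions: MeOH, conc. HCl (cat.), rt
Reagents that add atoms: none
Why: Acid-catalysed condensation of the ketone with the sulfonyl hydrazide to the hydrazone.

Step 14
Reactants: 23 sulfonylhydrazone; 20 C8 aldehyde
Product: 25 allylic alcohol (both C8 epimers), via vinyllithium 24 (not isolated)
Conditions: 23 (3 equiv), n-BuLi (6 equiv), THF, −78 to 0 °C; then 20, −78 °C; aq. NH4Cl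
Reagents that add atoms: none
Why: Shapiro reaction: the hydrazone dianion formed by deprotonation at the methyl group loses sulfinate and N2 to give the 2-lithio-1-alkene, which adds to the aldehyde; the new C8 carbinol forms as an epimer mixture that converges in step 15.

Step 15
Reactants: 25 allylic alcohol
Product: 26 α-methylene ketone (enone)
Conditions: Dess–Martin periodinane, NaHCO3, CH2Cl2, 0 °C to rt
Reagents that add atoms: none
Why: Dess–Martin oxidation of the secondary allylic alcohol removes the C8 centre; the tertiary C7 alcohol cannot be oxidised.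

Step 16
Reactants: 26 enone
Product: 27 β-hydroxy enone (free C2 hydroxyl)
Conditions: HF·pyridine, pyridine, THF, 0 °C to rt
Reagents that add atoms: none
Why: Cleavage of the secondary silyl ether under weakly acidic fluoride conditions, which avoid retro-aldol cleavage and β-elimination of the β-hydroxy ketone.

Step 17
Reactants: 27 β-hydroxy enone
Product: 29 syn-1,3-diol with (R)-C8, via boron chelate 28 (not isolated)
Conditions: Et2BOMe, THF/MeOH (4:1), −78 °C; NaBH4, −78 °C; AcOH, then MeOH co-evaporation
Reagents that add atoms: none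
Why: Narasaka–Prasad reduction: the C2 alkoxide and the ketone are held in a six-membered diethylboron chelate cis-fused to ring B, and external hydride attacks C8 from the face opposite C7a, giving the syn-1,3-diol with (R) configuration at C8.

Step 18
Reactants: 29 syn-1,3-diol
Product: 30 C2,C8-diacetate
Conditions: Ac2O, pyridine, DMAP (cat.), CH2Cl2, 0 °C to rt
Reagents that add atoms: acetic anhydride, CC(=O)OC(C)=O
Why: Acetylation of the two secondary hydroxyls; the hindered tertiary C7 hydroxyl should not react under these conditions.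

Step 19
Reactants: 30 C2,C8-diacetate
Product: 32 ring A hydroxy diacetate (C1'-OH; C8-OAc; C2-OAc), via dioxolanylium ion 31 (not isolated)
Conditions: Et2SBr·SbBrCl5 (1.1 equiv), MeNO2, −25 °C, 10 min; then sat. aq. NaHCO3; chromatographic separation of the C4' epimers
Reagents that add atoms: bromodiethylsulfonium bromopentachloroantimonate, CC[S+](Br)CC.Cl[Sb-](Cl)(Cl)(Cl)(Cl)Br; water, O
Why: Bromonium-induced cation–olefin cyclisation of the 1,5-diene: the trisubstituted alkene takes bromine, the 1,1-disubstituted alkene attacks the tertiary end through a chair with bromine equatorial (C2'–C3' bond), and the C8 acetate carbonyl captures the tertiary C1' cation as a spiro dioxolanylium ion with the new C–O bond axial, the bulky C8 avoiding the syn-axial C3' methyl, so that oxygen is cis to bromine; water opens the ion to the hydroxy acetate; the substrate is not expected to bias the face of the remote alkene, so the (4'S) product has to be separated from its C4' epimer.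

Step 20
Reactants: 32 ring A hydroxy diacetate
Product: 33 target, CNP0144982.1
Conditions: K2CO3, MeOH, rt
Reagents that add atoms: none
Why: Transesterification of the two acetates with methanol; the neopentyl secondary bromides and the tertiary alcohols are inert, and neither bromide has a hydroxyl placed for backside displacement.

**Compound list**

1 | but-3-yn-1-ol | C#CCCO | starting material
2 | (E)-alkenylalane, dimethyl[4-(dimethylalumanyloxy)-2-methylbut-1-enyl]alumane (not isolated) | C[Al](C)/C=C(\C)CCO[Al](C)C | intermediate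
3 | (E)-4-bromo-3-methylbut-3-en-1-ol | Br/C=C(\C)CCO | intermediate
4 | (E)-4-bromo-3-methylbut-3-enal | Br/C=C(\C)CC=O | intermediate
5 | tiglic aldehyde, (E)-2-methylbut-2-enal | C/C=C(\C)C=O | starting material
6 | triethyl phosphonoacetate | CCOC(=O)CP(=O)(OCC)OCC | starting material
7 | ethyl (2E,4E)-4-methylhexa-2,4-dienoate | C/C=C(\C)/C=C/C(=O)OCC | intermediate
8 | (2E,4E)-4-methylhexa-2,4-dienoic acid | C/C=C(\C)/C=C/C(=O)O | intermediate
9 | (S)-4-benzyloxazolidin-2-one | O=C1N[C@@H](Cc2ccccc2)CO1 | starting material
10 | (2E,4E)-4-methylhexa-2,4-dienoic pivalic anhydride (not isolated) | C/C=C(\C)/C=C/C(=O)OC(=O)C(C)(C)C | intermediate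
11 | (S)-4-benzyl-3-[(2E,4E)-4-methylhexa-2,4-dienoyl]oxazolidin-2-one | C/C=C(\C)/C=C/C(=O)N1[C@@H](Cc2ccccc2)COC1=O | intermediate
12 | dibutylboron (Z)-trienolate of 11 (not isolated) | CCCCB(CCCC)O/C(=C\C=C(/C)C=C)N1[C@@H](Cc2ccccc2)COC1=O | intermediate
13 | (S)-4-benzyl-3-[(2S,3R,5E)-6-bromo-3-hydroxy-5-methyl-2-[(1E)-2-methylbuta-1,3-dien-1-yl]hex-5-enoyl]oxazolidin-2-one | Br/C=C(\C)C[C@@H](O)[C@@H](C(=O)N1[C@@H](Cc2ccccc2)COC1=O)/C=C(\C)C=C | intermediate
14 | (2R,3R,5E)-6-bromo-5-methyl-2-[(1E)-2-methylbuta-1,3-dien-1-yl]hex-5-ene-1,3-diol | Br/C=C(\C)C[C@@H](O)[C@@H](CO)/C=C(\C)C=C | intermediate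
15 | (2R,3R,5E)-6-bromo-1,3-bis(tert-butyldimethylsilyloxy)-5-methyl-2-[(1E)-2-methylbuta-1,3-dien-1-yl]hex-5-ene (key-step precursor) | Br/C=C(\C)C[C@@H](O[Si](C)(C)C(C)(C)C)[C@@H](CO[Si](C)(C)C(C)(C)C)/C=C(\C)C=C | intermediate
16 | 4β-bromo-2α-(tert-butyldimethylsilyloxy)-1α-[(tert-butyldimethylsilyloxy)methyl]-3aβ,7-dimethyl-2,3,3a,4,5,7a-hexahydro-1H-indene, 7aα-H (key-step product) | CC(C)(C)[Si](C)(C)OC[C@@H]1[C@H](O[Si](C)(C)C(C)(C)C)C[C@]2(C)[C@@H](Br)CC=C(C)[C@@H]12 | intermediate
17 | 6α-(acetoxymercurio)-7β-hydroxy adduct of 16 (not isolated) | CC(C)(C)[Si](C)(C)OC[C@@H]1[C@H](O[Si](C)(C)C(C)(C)C)C[C@]2(C)[C@@H](Br)C[C@H]([Hg]OC(C)=O)[C@@](C)(O)[C@@H]12 | intermediate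
18 | 4β-bromo-2α-(tert-butyldimethylsilyloxy)-1α-[(tert-butyldimethylsilyloxy)methyl]-3aβ,7α-dimethyloctahydro-1H-inden-7β-ol | CC(C)(C)[Si](C)(C)OC[C@@H]1[C@H](O[Si](C)(C)C(C)(C)C)C[C@]2(C)[C@@H](Br)CC[C@@](C)(O)[C@@H]12 | intermediate
19 | primary alcohol, 1α-hydroxymethyl analogue of 18 | OC[C@@H]1[C@H](O[Si](C)(C)C(C)(C)C)C[C@]2(C)[C@@H](Br)CC[C@@](C)(O)[C@@H]12 | intermediate
20 | C8 aldehyde, 1α-formyl analogue of 18 | O=C[C@@H]1[C@H](O[Si](C)(C)C(C)(C)C)C[C@]2(C)[C@@H](Br)CC[C@@](C)(O)[C@@H]12 | intermediate
21 | 6-methylhept-5-en-2-one | CC(C)=CCCC(C)=O | starting material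
22 | 2,4,6-triisopropylbenzenesulfonohydrazide | CC(C)c1cc(C(C)C)c(S(=O)(=O)NN)c(C(C)C)c1 | starting material
23 | 6-methylhept-5-en-2-one 2,4,6-triisopropylbenzenesulfonylhydrazone | CC(C)=CCCC(C)=NNS(=O)(=O)c1c(C(C)C)cc(C(C)C)cc1C(C)C | intermediate
24 | 2-lithio-6-methylhepta-1,5-diene (not isolated) | [Li]C(=C)CCC=C(C)C | intermediate
25 | C8 allylic alcohol, 1α-[1-hydroxy-6-methyl-2-methylenehept-5-enyl] hydrindane, both C8 epimers | CC(C)=CCCC(=C)C(O)[C@@H]1[C@H](O[Si](C)(C)C(C)(C)C)C[C@]2(C)[C@@H](Br)CC[C@@](C)(O)[C@@H]12 | intermediate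
26 | C8 enone, 2α-silyloxy | CC(C)=CCCC(=C)C(=O)[C@@H]1[C@H](O[Si](C)(C)C(C)(C)C)C[C@]2(C)[C@@H](Br)CC[C@@](C)(O)[C@@H]12 | intermediate
27 | C8 enone, 2α-hydroxy | CC(C)=CCCC(=C)C(=O)[C@@H]1[C@H](O)C[C@]2(C)[C@@H](Br)CC[C@@](C)(O)[C@@H]12 | intermediate
28 | diethylboron chelate of 27 (not isolated) | CC(C)=CCCC(=C)C(=O)[C@@H]1[C@H](OB(CC)CC)C[C@]2(C)[C@@H](Br)CC[C@@](C)(O)[C@@H]12 | intermediate
29 | (8R) syn-1,3-diol, 2α,7β-dihydroxy-1α-[(R)-1-hydroxy-6-methyl-2-methylenehept-5-enyl] hydrindane | CC(C)=CCCC(=C)[C@H](O)[C@@H]1[C@H](O)C[C@]2(C)[C@@H](Br)CC[C@@](C)(O)[C@@H]12 | intermediate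
30 | C2,C8-diacetate of 29 | CC(C)=CCCC(=C)[C@H](OC(C)=O)[C@@H]1[C@H](OC(C)=O)C[C@]2(C)[C@@H](Br)CC[C@@](C)(O)[C@@H]12 | intermediate
31 | spiro 2-methyl-1,3-dioxolan-2-ylium ion on C1'/C8, bromopentachloroantimonate salt (not isolated) | CC1(C)C[C@]2([O+]=C(C)O[C@@H]2[C@@H]3[C@H](OC(C)=O)C[C@]4(C)[C@@H](Br)CC[C@@](C)(O)[C@@H]34)CC[C@@H]1Br.Cl[Sb-](Cl)(Cl)(Cl)(Cl)Br | intermediate
32 | ring A hydroxy diacetate, C1'-OH, C8-OAc, C2-OAc | CC1(C)C[C@@](O)([C@H](OC(C)=O)[C@@H]2[C@H](OC(C)=O)C[C@]3(C)[C@@H](Br)CC[C@@](C)(O)[C@@H]23)CC[C@@H]1Br | intermediate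
33 | (1S,2R,3aS,4S,7R,7aS)-4-bromo-1-{(R)-[(1R,4S)-4-bromo-1-hydroxy-3,3-dimethylcyclohexyl](hydroxy)methyl}-3a,7-dimethyloctahydro-1H-indene-2,7-diol | CC1(C)C[C@@](O)([C@H](O)[C@@H]2[C@H](O)C[C@]3(C)[C@@H](Br)CC[C@@](C)(O)[C@@H]23)CC[C@@H]1Br | target

**Step count and risks**

Total: 20 steps. Longest linear sequence: 17 steps (steps 3–12 and 14–20, from tiglic aldehyde).

Steps most likely to fail:

Step 9. The cis-fused fold may compete with the trans-fused one, and at the temperature the unactivated bromoalkene needs, polymerisation of the diene or loss of a silyl group may overtake cycloaddition. The fallback reshapes the tether and sets out from diol 14. Treatment with t-Bu2Si(OTf)2 and 2,6-lutidine ties both oxygens into the six-membered di-tert-butylsilylene triene F1. The ring freezes rotation about C1–C2, so a faster cycloaddition at lower temperature is expected, and it holds both oxygen substituents on the α face, which the angular methyl can avoid only in the trans fold. Heating F1 in toluene should give the silylene-bridged trans-hydrindene F2; HF·pyridine releases the hydrindene diol F3, and TBSOTf with 2,6-lutidine returns to the route at 16.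

Step 19. The bromonium ion may be taken by bromide or lose a proton before the ester-deactivated 1,1-disubstituted alkene attacks, and the remote alkene is brominated without facial preference. The fallback sets out from 30 and closes ring A with mercury instead of bromine. Hg(OTf)2 with N,N-dimethylaniline in MeNO2 at −20 °C forms the mercurinium ion reversibly and without halide interception; the same acetate capture and an aqueous NaBr work-up should give the ring A alkylmercuric bromide F4. Its C4' epimers are separated at this stage, before bromine is introduced. Bromodemercuration with Br2 in pyridine at 0 °C in the dark (electrophilic cleavage with retention) returns to the route at 32. This fallback answers the interception problem but not the facial one.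

Step 6. Enolisation at the remote C6 methyl of the dienoyl imide may be incomplete or not regioselective, and the geometry of the new C3=C4 bond may scramble. The fallback separates deconjugation from the aldol and sets out from acid 8. The dianion formed with LiN(i-Pr)2 (2.2 equiv) in THF/DMPU at −78 °C is protonated kinetically at the α-carbon with AcOH to give (E)-4-methylhexa-3,5-dienoic acid F5, whose (E)-isomer is purified here. Its pivalic mixed anhydride F6 (not isolated) acylates 9 to the (E)-4-methylhexa-3,5-dienoyl imide F7. The doubly activated α-CH2 of F7 is enolised by Bu2BOTf and Et3N under standard conditions to the same enolate 12, and addition of 4 returns to the route at 13.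

Further compounds
F1 | step 9 | di-tert-butylsilylene acetal of diol 14 (silylene triene) | Br/C=C(\C)C[C@H]1O[Si](C(C)(C)C)(C(C)(C)C)OC[C@H]1/C=C(\C)C=C
F2 | step 9 | silylene-bridged 4β-bromo trans-hydrindene | CC(C)(C)[Si]1(C(C)(C)C)OC[C@@H]2[C@H](O1)C[C@]3(C)[C@@H](Br)CC=C(C)[C@@H]23
F3 | step 9 | 4β-bromo-1α-(hydroxymethyl)-3aβ,7-dimethyl-2,3,3a,4,5,7a-hexahydro-1H-inden-2α-ol | OC[C@@H]1[C@H](O)C[C@]2(C)[C@@H](Br)CC=C(C)[C@@H]12
F4 | step 19 | ring A alkylmercuric bromide (C4'-HgBr analogue of 32) | CC1(C)C[C@@](O)([C@H](OC(C)=O)[C@@H]2[C@H](OC(C)=O)C[C@]3(C)[C@@H](Br)CC[C@@](C)(O)[C@@H]23)CC[C@@H]1[Hg]Br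
F5 | step 6 | (E)-4-methylhexa-3,5-dienoic acid | OC(=O)C/C=C(\C)C=C
F6 | step 6 | (E)-4-methylhexa-3,5-dienoic pivalic anhydride | CC(C)(C)C(=O)OC(=O)C/C=C(\C)C=C
F7 | step 6 | (S)-4-benzyl-3-[(E)-4-methylhexa-3,5-dienoyl]oxazolidin-2-one | O=C(C/C=C(\C)C=C)N1[C@@H](Cc2ccccc2)COC1=O
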